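The 5-hydroxy-5,6-dihydro-2H-pyran-2-one ring (O1, C2–C6) is traced back to a 2-furyl carbinol: the four furan carbons become C2–C5, the carbinol carbon is C6 and its oxygen is O1. One oxidative ring expansion of furan 23 therefore builds the whole pyranone, with C6 (S), C7 (R, oxygen silylated), C8 (S) and flavanone C2 (S) already in place. The precursor comes from a differentiated phloroglucinol ether by two directed metalations: the first joins the arene to the benzylic carbon of (2S,3S)-phenylglycidol (C8), the second acylates it for a Mitsunobu closure of the flavanone. Lactol oxidation, cis-selective ketone reduction and acid deprotection complete the route.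

Key step: step 14

Remark: lactone numbering (O1, C2=O, C3=C4, C5, C6, chain C7, C8) is used throughout; 4 and 9 are taken as catalogue chemicals; C6 is S in 23–26 and R in 27 and 28 only because the CIP priorities change, not the geometry.

Abbreviations: MOM = methoxymethyl; TBS = tert-butyldimethylsilyl; Fl = (2S)-5,7-bis(methoxymethoxy)-4-oxo-2-phenylchroman-6-yl.

Step 1
Reactants: 1 phloroglucinol
Product: 2 3,5-bis(methoxymethoxy)phenol
Conditions: MOMCl (2.0 equiv), i-Pr2NEt (2.2 equiv), CH2Cl2/DMF, 0 °C → rt; chromatography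
Reagents that add atoms: chloromethyl methyl ether, COCCl
Why: Williamson-type O-alkylation of the symmetric triphenol with two equivalents of MOMCl should give the bis-ether as the main part of a statistical mixture (mono- and tris-ethers separated), which leaves the oxygen destined to become the flavanone ring oxygen different from the two that end as the 5- and 7-hydroxyls.

Step 2
Reactants: 2 3,5-bis(methoxymethoxy)phenol
Product: 3 1-(benzyloxy)-3,5-bis(methoxymethoxy)benzene
Conditions: BnBr, K2CO3, acetone, reflux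
Reagents that add atoms: benzyl bromide, BrCc1ccccc1
Why: Williamson benzylation of the remaining phenol installs a group that directs metalation less strongly than MOM and can later be removed by hydrogenolysis without touching MOM or silyl ethers.

Step 3
Reactants: 3 1-(benzyloxy)-3,5-bis(methoxymethoxy)benzene; 4 (2S,3S)-3-phenylglycidol
Product: 7 (2R,3S)-3-[4-(benzyloxy)-2,6-bis(methoxymethoxy)phenyl]-3-phenylpropane-1,2-diol, via aryllithium 5 (not isolated), via arylmagnesium bromide 6 (not isolated)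
Conditions: 3 (3 equiv), n-BuLi, THF, 0 °C; MgBr2·OEt2, −20 °C; CuI (10 mol%), then 4, −30 → 0 °C (the first equivalent of 6 is consumed by the hydroxyl of 4 and returns 3); aq NH4Cl
Reagents that add atoms: none
Why: Directed ortho-metalation should occur at the ring CH flanked by both MOM ethers, and copper-catalysed SN2 opening of the epoxy alcohol by the aryl Grignard reagent at the benzylic carbon with inversion sets C8 (S) while C7 keeps the epoxide geometry and becomes R, so the aryl–C8 bond is formed para to the benzyloxy group.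

Step 4
Reactants: 7 (2R,3S)-3-[4-(benzyloxy)-2,6-bis(methoxymethoxy)phenyl]-3-phenylpropane-1,2-diol
Product: 8 bis-TBS ether of 7 [(2R,3S)-1,2-bis(TBS-oxy)-3-aryl-3-phenylpropane]
Conditions: TBSCl (3 equiv), imidazole, DMAP (cat.), DMF, 45 °C
Reagents that add atoms: tert-butyldimethylsilyl chloride, CC(C)(C)[Si](C)(C)Cl
Why: Silylation of both hydroxyls (the hindered secondary one needs warming and DMAP) masks the diol for the second metalation and places on O7 the silyl group that the key step requires.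

Step 5
Reactants: 9 ethyl (R)-3-hydroxy-3-phenylpropanoate
Product: 10 (R)-3-hydroxy-N-methoxy-N-methyl-3-phenylpropanamide
Conditions: MeNHOMe·HCl, i-PrMgCl (excess), THF, −20 → 0 °C
Reagents that add atoms: N,O-dimethylhydroxylamine hydrochloride, CNOC.Cl
Why: Magnesium-amide aminolysis of the ester (Weinreb amide formation) proceeds with the hydroxyl as its alkoxide and does not touch the carbinol centre.

Step 6
Reactants: 8 bis-TBS ether of 7; 10 (R)-3-hydroxy-N-methoxy-N-methyl-3-phenylpropanamide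
Product: 13 (3R)-1-{6-(benzyloxy)-3-[(1S,2R)-2,3-bis(TBS-oxy)-1-phenylpropyl]-2,4-bis(methoxymethoxy)phenyl}-3-hydroxy-3-phenylpropan-1-one, via ring-lithiated arene 11 (not isolated), via lithium alkoxide 12 (not isolated)
Conditions: 8, n-BuLi, TMEDA, THF, −20 → 0 °C; 10 (1.5 equiv) pre-treated with LiHMDS (1.0 equiv), THF, −78 °C, then added; −78 → 0 °C; aq NH4Cl
Reagents that add atoms: none
Why: Directed ortho-metalation at the only remaining type of ring CH (between a MOM ether and the benzyloxy group) followed by Weinreb ketone synthesis places the C-ring carbons next to the benzyloxy oxygen; the amide is used as its alkoxide so that β-elimination is suppressed and the R carbinol centre is carried over unchanged.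

Step 7
Reactants: 13 (3R)-β-hydroxy ketone with benzyl ether
Product: 14 (3R)-1-{3-[(1S,2R)-2,3-bis(TBS-oxy)-1-phenylpropyl]-6-hydroxy-2,4-bis(methoxymethoxy)phenyl}-3-hydroxy-3-phenylpropan-1-one
Conditions: H2 (1 atm), 10% Pd/C, EtOAc, rt
Reagents that add atoms: none
Why: Hydrogenolysis of the aryl benzyl ether in neutral ethyl acetate is much faster than loss of the secondary benzylic hydroxyl and frees only the phenol para to C8, so the later ring closure can give the 6-substituted flavanone alone.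

Step 8
Reactants: 14 (3R)-hydroxy ketone with free phenol
Product: 15 (2S)-6-[(1S,2R)-2,3-bis(TBS-oxy)-1-phenylpropyl]-5,7-bis(methoxymethoxy)-2-phenylchroman-4-one
Conditions: PPh3, DIAD, THF, 0 °C → rt
Reagents that add atoms: none
Why: Intramolecular Mitsunobu etherification (6-exo-tet attack of the hydrogen-bonded phenol on the activated benzylic carbinol) closes the pyranone ring with inversion, turning the R carbinol into the (2S)-flavanone centre.

Step 9
Reactants: 15 (2S)-flavanone bis-TBS ether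
Product: 16 (2S)-6-[(1S,2R)-2-(TBS-oxy)-3-hydroxy-1-phenylpropyl]-5,7-bis(methoxymethoxy)-2-phenylchroman-4-one
Conditions: HF·pyridine, pyridine, THF, 0 °C → rt
Reagents that add atoms: none
Why: Buffered HF·pyridine cleaves the unhindered primary silyl ether far faster than the secondary one next to the diarylmethine, and the non-basic medium leaves the flavanone and the MOM ethers intact.

Step 10
Reactants: 16 primary alcohol
Product: 17 (2R,3S)-2-(TBS-oxy)-3-Fl-3-phenylpropanal
Conditions: Dess–Martin periodinane, pyridine, CH2Cl2, 0 °C → rt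
Reagents that add atoms: none
Why: Dess–Martin oxidation under buffered, non-basic conditions should give the α-silyloxy aldehyde without epimerising C7 or opening the flavanone.

Step 11
Reactants: 17 (2R,3S)-2-(TBS-oxy)-3-Fl-3-phenylpropanal; 18 furan
Product: 21 (2R,3S)-2-(TBS-oxy)-1-(furan-2-yl)-3-Fl-3-phenylpropan-1-ol (C1 epimer mixture), via 2-furyllithium 19 (not isolated), via 2-furylmagnesium bromide 20 (not isolated)
Conditions: furan, n-BuLi, THF, 0 °C; MgBr2·OEt2; then 17 (20: 1.5 equiv), −78 °C; aq NH4Cl at −78 °C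
Reagents that add atoms: none
Why: Grignard addition at −78 °C is selective for the aldehyde over the hindered, electron-rich flavanone carbonyl and avoids strongly basic furyllithium; the new carbinol centre is not controlled because it is erased in step 12.

Step 12
Reactants: 21 furyl carbinol epimer mixture
Product: 22 (2R,3S)-2-(TBS-oxy)-1-(furan-2-yl)-3-Fl-3-phenylpropan-1-one
Conditions: Dess–Martin periodinane, pyridine, CH2Cl2, rt
Reagents that add atoms: none
Why: Dess–Martin oxidation of the furyl carbinol gives the 2-acylfuran that serves as substrate for catalyst-controlled reduction.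

Step 13
Reactants: 22 2-acylfuran
Product: 23 (1S,2R,3S)-2-(TBS-oxy)-1-(furan-2-yl)-3-Fl-3-phenylpropan-1-ol
Conditions: RuCl[(S,S)-TsDPEN](p-cymene) (2 mol%), HCO2H/Et3N (5:2), CH2Cl2, rt; stopped when 22 is consumed
Reagents that add atoms: none
Why: Noyori asymmetric transfer hydrogenation of the 2-acylfuran: the (S,S) catalyst treats the furan as the aryl group and delivers hydride to give the S carbinol at C6 under catalyst control (the sense of acetophenone to (S)-1-phenylethanol), while the 2,4,6-trioxygenated flavanone ketone should react much more slowly.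

Step 14
Reactants: 23 (1S,2R,3S)-2-(TBS-oxy)-1-(furan-2-yl)-3-Fl-3-phenylpropan-1-ol
Product: 25 (2S)-2-[(1R,2S)-1-(TBS-oxy)-2-Fl-2-phenylethyl]-6-hydroxy-2H-pyran-3(6H)-one (anomer mixture), via Z-ene-dione 24 (not isolated)
Conditions: VO(acac)2 (5 mol%), t-BuOOH (1.5 equiv, decane), CH2Cl2, 0 °C → rt
Reagents that add atoms: tert-butyl hydroperoxide, CC(C)(C)OO
Why: Achmatowicz rearrangement: the vanadium alkoxide formed at the C6 hydroxyl delivers the peroxide oxygen to the adjacent furan double bond, and the oxidised ring opens to Z-ene-dione 24, in which the former furan carbons are C5 (ketone), C4=C3 and C2 (aldehyde). The closest known reaction type is the VO(acac)2/t-BuOOH oxidation of secondary 2-furyl carbinols to 6-hydroxy-2H-pyran-3(6H)-ones. The pyranone ring closes by 6-exo-trig addition of the C6 hydroxyl to the C2 aldehyde, which forms the O1–C2 bond. The only new stereocentre is the lactol carbon C2, which is left uncontrolled because step 15 removes it, while C6, C7, C8 and the flavanone centre are not touched. The step needs oxidation of the furan in preference to the alkoxy-substituted flavanone arene and its ketone, which hydroxyl-directed delivery of the oxidant and the much higher nucleophilicity of the furan secure. The silyl ether on O7 keeps that oxygen from closing a bicyclic ketal onto C2.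

Step 15
Reactants: 25 pyranone lactol
Product: 26 (6S)-6-[(1R,2S)-1-(TBS-oxy)-2-Fl-2-phenylethyl]-2H-pyran-2,5(6H)-dione
Conditions: Jones reagent (CrO3, aq H2SO4), acetone, 0 °C, 10 min; crude product used at once
Reagents that add atoms: none
Why: Jones oxidation of the allylic lactol (hemiacetal to lactone) is fast at 0 °C and short enough for the aryl MOM ethers and the hindered silyl ether to survive, and C6 is not enolised in the acidic medium.

Step 16
Reactants: 26 keto-lactone
Product: 27 (5S,6R)-6-[(1R,2S)-1-(TBS-oxy)-2-Fl-2-phenylethyl]-5-hydroxy-5,6-dihydro-2H-pyran-2-one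
Conditions: NaBH4, CeCl3·7H2O, MeOH/CH2Cl2, −78 °C
Reagents that add atoms: none
Why: Luche reduction: 1,2-delivery of hydride to the C5 ketone of the nearly planar ene-dione from the face opposite the bulky C6 side chain should give the 5,6-cis alcohol (5S), and at −78 °C neither the lactone nor the flavanone carbonyl is reduced.

Step 17
Reactants: 27 protected lactone
Product: 28 (5S,6R)-6-{(1R,2S)-2-[(2S)-5,7-dihydroxy-4-oxo-2-phenylchroman-6-yl]-1-hydroxy-2-phenylethyl}-5-hydroxy-5,6-dihydro-2H-pyran-2-one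
Conditions: HCl (1.5 M in MeOH), 35–40 °C
Reagents that add atoms: none
Why: Acid-catalysed methanolysis removes the silyl ether and both MOM acetals in one operation under conditions in which the unsaturated lactone, the base-sensitive flavanone centre and the other stereocentres should be stable.

Compound list
1 | phloroglucinol | Oc1cc(O)cc(O)c1 | starting material
2 | 3,5-bis(methoxymethoxy)phenol | COCOc1cc(O)cc(OCOC)c1 | intermediate
3 | 1-(benzyloxy)-3,5-bis(methoxymethoxy)benzene | COCOc1cc(OCc2ccccc2)cc(OCOC)c1 | intermediate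
4 | (2S,3S)-3-phenylglycidol | OC[C@@H]1O[C@H]1c1ccccc1 | starting material
5 | [4-(benzyloxy)-2,6-bis(methoxymethoxy)phenyl]lithium (not isolated) | [Li]c1c(OCOC)cc(OCc2ccccc2)cc1OCOC | intermediate
6 | [4-(benzyloxy)-2,6-bis(methoxymethoxy)phenyl]magnesium bromide (not isolated) | Br[Mg]c1c(OCOC)cc(OCc2ccccc2)cc1OCOC | intermediate
7 | (2R,3S)-3-[4-(benzyloxy)-2,6-bis(methoxymethoxy)phenyl]-3-phenylpropane-1,2-diol | OC[C@H](O)[C@@H](c1ccccc1)c1c(OCOC)cc(OCc2ccccc2)cc1OCOC | intermediate
8 | bis-TBS ether of 7 | CC(C)(C)[Si](C)(C)OC[C@H](O[Si](C)(C)C(C)(C)C)[C@@H](c1ccccc1)c1c(OCOC)cc(OCc2ccccc2)cc1OCOC | intermediate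
9 | ethyl (R)-3-hydroxy-3-phenylpropanoate | CCOC(=O)C[C@@H](O)c1ccccc1 | starting material
10 | (R)-3-hydroxy-N-methoxy-N-methyl-3-phenylpropanamide | CON(C)C(=O)C[C@@H](O)c1ccccc1 | intermediate
11 | ring-lithiated 8, lithium between OMOM and OBn (not isolated) | CC(C)(C)[Si](C)(C)OC[C@H](O[Si](C)(C)C(C)(C)C)[C@@H](c1ccccc1)c1c(OCOC)cc(OCc2ccccc2)c([Li])c1OCOC | intermediate
12 | lithium alkoxide of 10 (not isolated) | CON(C)C(=O)C[C@@H](O[Li])c1ccccc1 | intermediate
13 | (3R)-1-{6-(benzyloxy)-3-[(1S,2R)-2,3-bis(TBS-oxy)-1-phenylpropyl]-2,4-bis(methoxymethoxy)phenyl}-3-hydroxy-3-phenylpropan-1-one | CC(C)(C)[Si](C)(C)OC[C@H](O[Si](C)(C)C(C)(C)C)[C@@H](c1ccccc1)c1c(OCOC)cc(OCc2ccccc2)c(C(=O)C[C@@H](O)c2ccccc2)c1OCOC | intermediate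
14 | (3R)-1-{3-[(1S,2R)-2,3-bis(TBS-oxy)-1-phenylpropyl]-6-hydroxy-2,4-bis(methoxymethoxy)phenyl}-3-hydroxy-3-phenylpropan-1-one | CC(C)(C)[Si](C)(C)OC[C@H](O[Si](C)(C)C(C)(C)C)[C@@H](c1ccccc1)c1c(OCOC)cc(O)c(C(=O)C[C@@H](O)c2ccccc2)c1OCOC | intermediate
15 | (2S)-6-[(1S,2R)-2,3-bis(TBS-oxy)-1-phenylpropyl]-5,7-bis(methoxymethoxy)-2-phenylchroman-4-one | CC(C)(C)[Si](C)(C)OC[C@H](O[Si](C)(C)C(C)(C)C)[C@@H](c1ccccc1)c1c(OCOC)cc2c(c1OCOC)C(=O)C[C@@H](c1ccccc1)O2 | intermediate
16 | (2S)-6-[(1S,2R)-2-(TBS-oxy)-3-hydroxy-1-phenylpropyl]-5,7-bis(methoxymethoxy)-2-phenylchroman-4-one | OC[C@H](O[Si](C)(C)C(C)(C)C)[C@@H](c1ccccc1)c1c(OCOC)cc2c(c1OCOC)C(=O)C[C@@H](c1ccccc1)O2 | intermediate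
17 | (2R,3S)-2-(TBS-oxy)-3-Fl-3-phenylpropanal | O=C[C@H](O[Si](C)(C)C(C)(C)C)[C@@H](c1ccccc1)c1c(OCOC)cc2c(c1OCOC)C(=O)C[C@@H](c1ccccc1)O2 | intermediate
18 | furan | c1ccoc1 | starting material
19 | 2-furyllithium (not isolated) | [Li]c1ccco1 | intermediate
20 | 2-furylmagnesium bromide (not isolated) | Br[Mg]c1ccco1 | intermediate
21 | (2R,3S)-2-(TBS-oxy)-1-(furan-2-yl)-3-Fl-3-phenylpropan-1-ol, C1 epimer mixture | OC(c1ccco1)[C@H](O[Si](C)(C)C(C)(C)C)[C@@H](c1ccccc1)c1c(OCOC)cc2c(c1OCOC)C(=O)C[C@@H](c1ccccc1)O2 | intermediate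
22 | (2R,3S)-2-(TBS-oxy)-1-(furan-2-yl)-3-Fl-3-phenylpropan-1-one | O=C(c1ccco1)[C@H](O[Si](C)(C)C(C)(C)C)[C@@H](c1ccccc1)c1c(OCOC)cc2c(c1OCOC)C(=O)C[C@@H](c1ccccc1)O2 | intermediate
23 | (1S,2R,3S)-2-(TBS-oxy)-1-(furan-2-yl)-3-Fl-3-phenylpropan-1-ol | c1coc(c1)[C@H]([C@H](O[Si](C)(C)C(C)(C)C)[C@@H](c2ccccc2)c2c(OCOC)cc3c(c2OCOC)C(=O)C[C@@H](c2ccccc2)O3)O | intermediate
24 | (2Z,5S,6R,7S)-6-(TBS-oxy)-5-hydroxy-4-oxo-7-Fl-7-phenylhept-2-enal (not isolated) | O=C/C=C\C(=O)[C@H]([C@H](O[Si](C)(C)C(C)(C)C)[C@@H](c1ccccc1)c1c(OCOC)cc2c(c1OCOC)C(=O)C[C@@H](c1ccccc1)O2)O | intermediate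
25 | (2S)-2-[(1R,2S)-1-(TBS-oxy)-2-Fl-2-phenylethyl]-6-hydroxy-2H-pyran-3(6H)-one, anomer mixture | OC1C=CC(=O)[C@H]([C@H](O[Si](C)(C)C(C)(C)C)[C@@H](c2ccccc2)c2c(OCOC)cc3c(c2OCOC)C(=O)C[C@@H](c2ccccc2)O3)O1 | intermediate
26 | (6S)-6-[(1R,2S)-1-(TBS-oxy)-2-Fl-2-phenylethyl]-2H-pyran-2,5(6H)-dione | O=C1C=CC(=O)[C@H]([C@H](O[Si](C)(C)C(C)(C)C)[C@@H](c2ccccc2)c2c(OCOC)cc3c(c2OCOC)C(=O)C[C@@H](c2ccccc2)O3)O1 | intermediate
27 | (5S,6R)-6-[(1R,2S)-1-(TBS-oxy)-2-Fl-2-phenylethyl]-5-hydroxy-5,6-dihydro-2H-pyran-2-one | O=C1C=C[C@H](O)[C@H]([C@H](O[Si](C)(C)C(C)(C)C)[C@@H](c2ccccc2)c2c(OCOC)cc3c(c2OCOC)C(=O)C[C@@H](c2ccccc2)O3)O1 | intermediate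
28 | (5S,6R)-6-{(1R,2S)-2-[(2S)-5,7-dihydroxy-4-oxo-2-phenylchroman-6-yl]-1-hydroxy-2-phenylethyl}-5-hydroxy-5,6-dihydro-2H-pyran-2-one | O=C1C=C[C@H](O)[C@H]([C@H](O)[C@@H](c2ccccc2)c2c(O)cc3c(c2O)C(=O)C[C@@H](c2ccccc2)O3)O1 | target

Total step count: 17. Longest linear sequence: 16 (steps 1–4 and 6–17; step 5 is a side branch).

Steps most likely to fail

Step 3. The aryl group carries two ortho substituents, so SN2 delivery to the benzylic epoxide carbon may stall, or attack may leak to C2 of the glycidol. The fallback sets out from 5 and returns at 7; it sets C8 by conjugate addition and C7 by enolate oxidation. Aryllithium 5 is formylated with DMF to 4-(benzyloxy)-2,6-bis(methoxymethoxy)benzaldehyde F1. Horner–Wadsworth–Emmons reaction with diethyl {2-oxo-2-[(4R)-2-oxo-4-phenyloxazolidin-3-yl]ethyl}phosphonate (LiCl, i-Pr2NEt, MeCN) should give the (E)-enoyl imide F2. PhMgBr/CuBr·SMe2 should add phenyl to the β-carbon from the face opposite the auxiliary phenyl in the chelated s-cis conformer, giving the (3S)-3-aryl-3-phenylpropanoyl imide F3. The sodium Z-enolate (NaHMDS, −78 °C) is hydroxylated by 2-(phenylsulfonyl)-3-phenyloxaziridine anti to the auxiliary substituent to give the (2R)-hydroxy imide F4. LiBH4 (THF/MeOH) then reduces F4 to diol 7 and releases the auxiliary.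

Step 8. The activated benzylic oxygen of 14 may be lost by elimination towards the ketone, giving a chalcone that recloses without control and erodes the flavanone centre. The fallback sets out from 8 and returns at 15; it sets the centre by ligand-controlled conjugate addition. Ring-lithiated arene 11 is acylated with N-methoxy-N-methylacetamide to the acetophenone F5. Hydrogenolysis (H2, Pd/C, EtOAc) gives the 2'-hydroxyacetophenone F6. DMF dimethyl acetal (toluene, 90 °C) gives the enaminone F7, which should cyclise with PPTS to the chromone F8. Pd(OCOCF3)2/(R)-t-BuPyOX-catalysed conjugate addition of phenylboronic acid (NH4PF6, H2O, ClCH2CH2Cl, 60 °C) then installs the 2-phenyl group and should give 15; the ligand enantiomer is chosen, by analogy with cyclic enones, for the 2S product.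

Step 13. The ruthenium hydride may also reduce the flavanone carbonyl (the (S,S) catalyst is the matched one for a (2S)-flavanone), or turn over slowly at the hindered α-silyloxy ketone. The fallback sets out from 21 and returns at 23; it uses no ketone reduction. The C1 epimers of 21 are separated, and the 1S epimer is 23. The 1R epimer F9, expected as the Felkin–Anh product of step 11, is inverted by Mitsunobu esterification with chloroacetic acid (PPh3, DIAD, toluene) to the (1S)-chloroacetate F10. Thiourea/NaHCO3 in EtOH should cleave F10 to 23 without base strong enough to open the flavanone.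

Further compounds
F1 | step 3 | 4-(benzyloxy)-2,6-bis(methoxymethoxy)benzaldehyde | O=Cc1c(OCOC)cc(OCc2ccccc2)cc1OCOC
F2 | step 3 | (4R)-3-{(E)-3-[4-(benzyloxy)-2,6-bis(methoxymethoxy)phenyl]acryloyl}-4-phenyloxazolidin-2-one | O=C(/C=C/c1c(OCOC)cc(OCc2ccccc2)cc1OCOC)N1[C@H](c2ccccc2)COC1=O
F3 | step 3 | (4R)-3-{(3S)-3-[4-(benzyloxy)-2,6-bis(methoxymethoxy)phenyl]-3-phenylpropanoyl}-4-phenyloxazolidin-2-one | O=C(C[C@@H](c1ccccc1)c1c(OCOC)cc(OCc2ccccc2)cc1OCOC)N1[C@H](c2ccccc2)COC1=O
F4 | step 3 | (4R)-3-{(2R,3S)-3-[4-(benzyloxy)-2,6-bis(methoxymethoxy)phenyl]-2-hydroxy-3-phenylpropanoyl}-4-phenyloxazolidin-2-one | O=C([C@H](O)[C@@H](c1ccccc1)c1c(OCOC)cc(OCc2ccccc2)cc1OCOC)N1[C@H](c2ccccc2)COC1=O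
F5 | step 8 | 1-{6-(benzyloxy)-3-[(1S,2R)-2,3-bis(TBS-oxy)-1-phenylpropyl]-2,4-bis(methoxymethoxy)phenyl}ethan-1-one | CC(C)(C)[Si](C)(C)OC[C@H](O[Si](C)(C)C(C)(C)C)[C@@H](c1ccccc1)c1c(OCOC)cc(OCc2ccccc2)c(C(C)=O)c1OCOC
F6 | step 8 | 1-{3-[(1S,2R)-2,3-bis(TBS-oxy)-1-phenylpropyl]-6-hydroxy-2,4-bis(methoxymethoxy)phenyl}ethan-1-one | CC(C)(C)[Si](C)(C)OC[C@H](O[Si](C)(C)C(C)(C)C)[C@@H](c1ccccc1)c1c(OCOC)cc(O)c(C(C)=O)c1OCOC
F7 | step 8 | (E)-1-{3-[(1S,2R)-2,3-bis(TBS-oxy)-1-phenylpropyl]-6-hydroxy-2,4-bis(methoxymethoxy)phenyl}-3-(dimethylamino)prop-2-en-1-one | CC(C)(C)[Si](C)(C)OC[C@H](O[Si](C)(C)C(C)(C)C)[C@@H](c1ccccc1)c1c(OCOC)cc(O)c(C(=O)/C=C/N(C)C)c1OCOC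
F8 | step 8 | 6-[(1S,2R)-2,3-bis(TBS-oxy)-1-phenylpropyl]-5,7-bis(methoxymethoxy)-4H-chromen-4-one | CC(C)(C)[Si](C)(C)OC[C@H](O[Si](C)(C)C(C)(C)C)[C@@H](c1ccccc1)c1c(OCOC)cc2c(c1OCOC)C(=O)C=CO2
F9 | step 13 | (1R,2R,3S)-2-(TBS-oxy)-1-(furan-2-yl)-3-Fl-3-phenylpropan-1-ol | c1coc(c1)[C@@H]([C@H](O[Si](C)(C)C(C)(C)C)[C@@H](c2ccccc2)c2c(OCOC)cc3c(c2OCOC)C(=O)C[C@@H](c2ccccc2)O3)O
F10 | step 13 | (1S,2R,3S)-2-(TBS-oxy)-1-(furan-2-yl)-3-Fl-3-phenylpropyl chloroacetate | c1coc(c1)[C@H]([C@H](O[Si](C)(C)C(C)(C)C)[C@@H](c2ccccc2)c2c(OCOC)cc3c(c2OCOC)C(=O)C[C@@H](c2ccccc2)O3)OC(=O)CCl
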